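## Structural features

The target is a 2-aryl-3-hydroxymethyl-2,3-dihydrobenzofuran, an 8,3'-neolignan whose two C6–C3 units are also joined through an oxygen bridge from C4' to C7. Ring A (3,4,5-trimethoxyphenyl) sits on C7, which also carries the ring oxygen O4'. Its neighbour C8 is bonded to C3' of ring B and to the hydroxymethyl carbon C9, so the dihydrofuran ring consists of O4', C7, C8, C3' and C4'. Ring B carries a methoxy group at C5' and, para to O4' at C1', an (E)-3-hydroxyprop-1-enyl chain (C7'–C9'). C7 (R) and C8 (S) are adjacent stereocentres with ring A and C9 trans, the more stable arrangement. Fragile points are the C7–O4' bond (benzylic to an electron-rich ring, so open to ionisation and hydrogenolysis), the acid-sensitive cinnamyl-type alcohol, and C8 whenever C9 is a carbonyl group (epimerisation, and β-elimination of O4' that would endanger C7). The real difficulty is the absolute and relative control of the two contiguous stereocentres while the C1' chain stays unsaturated. The key step uses the 1,2-pattern "O4' on C7, one oxygenated carbon on C8": this is what remains when the ortho phenol oxygen and a CO-derived carbon are added across a C7≡C8 triple bond between ring A and C3' of ring B.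

## Logic of the disconnections

17 ⇒ 16. No skeletal bond is cut; the C9' carbinol is traced back to an ester carbonyl. The cinnamyl-type alcohol is the most sensitive part of 17 and is therefore unveiled last. The chain travels as a robust conjugated ester. The forward step must reduce 1,2 only and be worked up without acid.

16 ⇒ 14 + 15. The C7'=C8' double bond is cut. The three-carbon chain shrinks to the formyl carbon C7', which ring B owns from 1 onwards, and C8'–C9' come from 15. The forward step must give the E alkene and tolerate the free C9 hydroxyl.

14 ⇒ 12 (through 13). The C9 carbinol is taken back to an acyl group on nitrogen (the C9–N bond of 12) and the formyl group to its acetal. 12 is the compound in which the absolute configuration is secured, and one reduction both releases the auxiliary and puts C9 at its final oxidation level. Hydride must attack the exocyclic carbonyl, C8 must not epimerise, and the acetal must last until the reduction is over.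

12 ⇒ 8 + 9. The C9–N bond is cut, giving racemic 8 and enantiopure 9. This is a resolution: the configuration of C7 and C8 is selected, not created. It is preferred to a catalytic enantioselective reduction of the C7=C8 bond of 7, which would be shorter but has no adequate precedent for a tetrasubstituted 2-aryl-3-alkoxycarbonyl benzofuran. All earlier intermediates may then be achiral or racemic. The price is at most half of the material, and the forward step needs carboxyl activation without acid and separable diastereomers.

8 ⇒ 7. The C7–H and C8–H bonds are removed (no skeletal bond), which restores the aromatic furan and erases both stereocentres. The forward reduction must add hydrogen across C7=C8 and deliver trans; this is secured by thermodynamic protonation at C8, which is α to the ester. It must spare the aryl ethers.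

7 ⇒ 6. The two acetal C–O bonds at C7' are cut. A free formyl group would not survive the dissolving metal of the next step. The acetal is placed after furan closure because, para to a free phenol, it would be too labile to handle.

6 ⇒ 5. O4'–C7 and C8–C9 are cut, which opens the furan ring and removes C9. This leaves a linear diarylalkyne, with C9 coming from a C1 gas and its alkoxy group from the solvent. Carbonyl insertion must outrun protonolysis of the C8–metal bond. The formyl group stays unmasked in 5, which makes 5 a stable vinylogous acid and makes the preceding unmasking of the phenol easy.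

5 ⇒ 4 ⇒ 2 + 3. The O-acetyl group is restored and the C8–C3' bond (sp–sp2) is cut, giving one simple arene per ring. The phenol oxygen must stay masked during the coupling and be freed afterwards without adding to the triple bond.

2 ⇒ 1. Only the O–acetyl bond is cut; the forward step is a routine acylation.

## Other disconnections considered

Alternative 1: The cut removes O4'–C7 and C7–C8. C7 with ring A becomes a one-carbon benzylic ylide, and ring B supplies C8 (with C9 attached) as the exocyclic carbon of an ortho-quinone methide.
- Forward key step: a carbonate base would expel sulfinate from the racemic sulfone A2 to give the quinone methide and would deprotonate the enantiopure benzylsulfonium salt A3. The ylide carbon would add to C8 (C7–C8), the ring would rearomatise to a phenoxide, and this would displace the sulfide at C7 (O4'–C7, 5-exo-tet) to give the silyl ether A1. Anti displacement in the favoured betaine would account for the trans relationship.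
- In its favour: the ring, both stereocentres and (through the chiral sulfide) the absolute configuration would arise in one step. On stereocontrol this is better than the chosen plan, whose key step makes no stereocentre and which pays for the absolute configuration with a resolution. It is also better in that C9 is at the alcohol level from the start.
- Against it here: the quinone methide carries a CH2OSi group on the methide carbon. Alkyl-substituted ortho-quinone methides of this kind can tautomerise to the ortho-vinylphenol (here an enol silyl ether) before they are intercepted, whereas the secure precedents use aryl-substituted or unsubstituted methides. The face selectivity of a 3,4,5-trimethoxybenzyl ylide on a sulfide such as that of A3 is an open question. A stoichiometric chiral sulfide is needed. A1 still lacks the C7'–C9' chain, which must be attached to the C1' bromide by cross-coupling.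
- Comparison: on structure, the chosen plan carries C7' from the first compound onwards, while the alternative adds it late. On mechanism, the chosen plan uses better charted steps, while the alternative puts more risk and more reward into one operation. On step economy the two are about equal (roughly four steps to A2, two to A3, two or three after A1), and the alternative is more convergent.

Alternative 2: C7–C8 and the bond from the carbonyl oxygen to C9 are cut, which reveals a 2,3-diaryloxetane. The oxetane is related to the target by exchanging its ring oxygen at C7 for O4'.
- Forward key step: irradiation of aldehyde A6 with styrene A5 would give the trans oxetane A4 through the triplet 1,4-biradical with the radical at benzylic C8. Removal of the silyl group and attack of O4' on C7 with inversion would open the strained ring, close the dihydrofuran and free the C9 hydroxyl in the bromo alcohol A7.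
- In its favour: the core skeleton and both stereocentres (relative sense) come from two very simple components in one step. The ring switch is driven by about 25 kcal/mol of strain and is stereospecific, so a trans oxetane maps onto the trans target. On step economy it is better than the chosen plan (about seven steps against ten).
- Against it here: the product is racemic, so on absolute configuration it is only the equal of the chosen plan and needs a resolution as well. The triplet energy of an aromatic aldehyde lies above that of a styrene, so energy transfer and styrene dimerisation would compete. The lowest triplet of the electron-rich A6 has little n,π* character. The aryl bromide of A5 is photolabile, and the long-lived biradical would give cis/trans mixtures. In the ring switch O4' could instead attack the primary carbon C9, or C7 could ionise.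
- Comparison: on structure, A7 needs the same late C1' coupling as A1. On mechanism, the photochemical step is much less certain than any step of the chosen plan. On step economy the alternative wins.

Alternative 3: The cut removes C3'–C8 and the C9–O bond. This leaves an aryl iodide whose ortho oxygen carries C7 with ring A and a vinyl group (C8=C9).
- Forward key step: a tin hydride would abstract iodine from C3' of the ether A9. The aryl radical would add 5-exo-trig to C8 (closing the dihydrofuran ring), and the primary C9 radical would be captured by a persistent nitroxide to give the alkoxyamine A8. Reductive N–O cleavage would later free the C9 hydroxyl.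
- In its favour: the C7 stereocentre would be in place before the key step and could come from an established catalytic enantioselective reaction (branched-selective allylic etherification of the phenoxide with [Ir(cod)Cl]2 and a chiral phosphoramidite). On absolute configuration this is better than the chosen plan. C9 arrives at the alcohol level. Iodine is abstracted much faster than bromine, so the C1' bromide should survive. The neutral radical conditions suit the benzylic ether.
- Against it here: the C8 configuration rests on substrate control in an early transition state. Trans should be preferred but probably not exclusively, and once C9 is a CH2O group C8 cannot be corrected; in the chosen plan C8 is α to an ester and trans is the thermodynamic outcome. A9 is a doubly activated ether between a 2,6-disubstituted phenol and an electron-rich allylic benzylic carbon, so it is hard to make selectively and liable to ionise or rearrange. The nitroxide also consumes the tin hydride, so both are needed in excess.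
- Comparison: on structure, it needs the same late C1' coupling. On mechanism, the radical cascade is well charted and the equal of the chosen key step. On step economy it is about equal (roughly nine steps).

Key step: step 4

Assumption: the elution order of the two imide diastereomers of step 7 cannot be foreseen; 12 is defined as the isomer with the (2R,3R) acyl part, to be identified by crystallography of 12 or by the levorotation of 17.

Remark on structures: 5 and 6 are consistent in name and connectivity and are used unchanged. While C9 is a carboxyl-level carbon the target-like trans arrangement has the descriptors (2R,3R); with C9 as CH2OH the same arrangement is (2R,3S), that is (7R,8S).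

## Route

Step 1
Reactants: 1 4-hydroxy-3-iodo-5-methoxybenzaldehyde
Product: 2 4-formyl-2-iodo-6-methoxyphenyl acetate
Conditions: Ac2O, Et3N, DMAP (cat.), CH2Cl2, 0 °C to rt
Reagents that add atoms: acetic anhydride, CC(=O)OC(C)=O
Why: Base-mediated O-acylation of the phenol; the acetate blocks O4' so that it cannot add to the alkyne during the coupling of step 2.

Step 2
Reactants: 2 4-formyl-2-iodo-6-methoxyphenyl acetate; 3 5-ethynyl-1,2,3-trimethoxybenzene
Product: 4 4-formyl-2-methoxy-6-[(3,4,5-trimethoxyphenyl)ethynyl]phenyl acetate
Conditions: PdCl2(PPh3)2 (2 mol%), CuI (2 mol%), Et3N, THF, rt, argon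
Reagents that add atoms: none
Why: Sonogashira coupling of an electron-poor aryl iodide, which should proceed at room temperature and forms C8–C3'; the tertiary amine leaves the aryl acetate intact, so no phenoxide is available for premature closure to a benzofuran that lacks C9.

Step 3
Reactants: 4 4-formyl-2-methoxy-6-[(3,4,5-trimethoxyphenyl)ethynyl]phenyl acetate
Product: 5 4-hydroxy-3-methoxy-5-[(3,4,5-trimethoxyphenyl)ethynyl]benzaldehyde
Conditions: K2CO3 (1.1 equiv), MeOH, 0 °C, 20 min; cold dilute aq. HCl to pH 5
Reagents that add atoms: none
Why: Base-mediated methanolysis (transesterification) of an aryl acetate; the departing phenoxide is stabilised by the para formyl group, which makes cleavage fast at 0 °C and also makes this phenoxide too poor a nucleophile for anionic 5-endo-dig attack on the alkyne under these conditions.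

Step 4
Reactants: 5 4-hydroxy-3-methoxy-5-[(3,4,5-trimethoxyphenyl)ethynyl]benzaldehyde
Product: 6 methyl 5-formyl-7-methoxy-2-(3,4,5-trimethoxyphenyl)benzofuran-3-carboxylate
Conditions: PdI2 (2 mol%), KI (20 mol%), CO–air 4:1 (40 atm), MeOH, 80 °C; work-up with dilute aq. HCl
Reagents that add atoms: carbon monoxide, [C-]#[O+]; methanol, CO
Why: Iodide-ligated divalent palladium ([PdI4]2−, kept in solution by the excess KI) coordinates the C7≡C8 triple bond and the phenol oxygen O4' attacks C7 anti to the metal, a 5-endo-dig closure that forms O4'–C7 and the furan ring and leaves a 3-benzofuranyl–palladium bond at C8. Under CO pressure this bond inserts CO and the acylpalladium iodide is cleaved by methanol, which forms C8–C9 as the methyl ester and releases zerovalent palladium and HI; oxygen converts these back into PdI2 and water. The closest known reaction type is the PdI2/KI-catalysed oxidative heterocyclisation–alkoxycarbonylation of alkynes that carry a tethered OH or NH group, and more generally the alkoxycarbonylative annulation of 2-alkynylphenols to benzofuran-3-carboxylates with divalent palladium under CO. No stereocentre is created: C7 and C8 become the sp2 carbons of the furan ring, and their configuration is settled in steps 6 and 7. Regiochemistry needs no control, because only attack at C7 closes a ring from O4'. The selectivity that matters is CO insertion against protonolysis of the C8–palladium bond, which would give the benzofuran without C9; the high CO partial pressure and the low standing concentration of HI (consumed in the reoxidation) should secure it. The formyl group takes no part, and any dimethyl acetal formed in the acidic methanol is returned to the aldehyde by the acidic work-up.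

Step 5
Reactants: 6 methyl 5-formyl-7-methoxy-2-(3,4,5-trimethoxyphenyl)benzofuran-3-carboxylate
Product: 7 methyl 5-(dimethoxymethyl)-7-methoxy-2-(3,4,5-trimethoxyphenyl)benzofuran-3-carboxylate
Conditions: HC(OMe)3, TsOH·H2O (2 mol%), MeOH, rt; Et3N quench
Reagents that add atoms: trimethyl orthoformate, COC(OC)OC
Why: Acid-catalysed acetalisation driven by the orthoformate as water scavenger; the acetal masks the formyl group against the electron-transfer reduction of step 6, and it is installed only now because with O4' inside the furan ring it is an ordinary aryl acetal and no longer one para to a free phenol.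

Step 6
Reactants: 7 methyl 5-(dimethoxymethyl)-7-methoxy-2-(3,4,5-trimethoxyphenyl)benzofuran-3-carboxylate
Product: 8 methyl (2RS,3RS)-5-(dimethoxymethyl)-7-methoxy-2-(3,4,5-trimethoxyphenyl)-2,3-dihydrobenzofuran-3-carboxylate (racemic trans isomer)
Conditions: Mg turnings (15 equiv), MeOH–THF, 0 °C to rt; aq. NH4Cl–NH3 buffer (pH 8)
Reagents that add atoms: none
Why: Dissolving-metal conjugate reduction (Mg in methanol) of the aryl-conjugated enoate, a reduction known for 2-arylbenzofuran-3-carboxylates; electron transfer and protonation at C7 are followed by protonation of the ester enolate at C8 under equilibrating conditions (Mg(OMe)2 in methanol), so the more stable trans isomer with ring A and the ester on opposite faces should result. Both stereocentres are set here in the relative sense only (racemate), and the basic medium leaves the acetal untouched.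

Step 7
Reactants: 8 methyl (2RS,3RS)-5-(dimethoxymethyl)-7-methoxy-2-(3,4,5-trimethoxyphenyl)-2,3-dihydrobenzofuran-3-carboxylate; 9 (4S)-4-benzyl-1,3-oxazolidin-2-one
Product: 12 (4S)-4-benzyl-3-{[(2R,3R)-5-(dimethoxymethyl)-7-methoxy-2-(3,4,5-trimethoxyphenyl)-2,3-dihydrobenzofuran-3-yl]carbonyl}-1,3-oxazolidin-2-one, via potassium carboxylate 10 (not isolated), via mixed pivalic anhydride 11 (not isolated)
Conditions: KOSiMe3, THF, 40 °C; PivCl, Et3N, −20 °C; 9, LiCl, −20 °C to rt; separation of the diastereomers on Et3N-washed silica
Reagents that add atoms: potassium trimethylsilanolate, C[Si](C)(C)[O-].[K+] (potassium of 10); pivaloyl chloride, CC(C)(C)C(Cl)=O (pivaloyl group of 11)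
Why: Cleavage of the methyl ester by silanolate gives the anhydrous carboxylate without an acidification that the acetal would not survive, and the mixed pivalic anhydride then N-acylates the oxazolidinone in the presence of LiCl and Et3N. No stereocentre is made: the racemate becomes two diastereomeric imides whose stereocentre C8 lies next to the auxiliary, so they should be separable on silica, and the isomer with the (2R,3R) acyl part is carried on.

Step 8
Reactants: 12 (4S)-4-benzyl-3-{[(2R,3R)-5-(dimethoxymethyl)-7-methoxy-2-(3,4,5-trimethoxyphenyl)-2,3-dihydrobenzofuran-3-yl]carbonyl}-1,3-oxazolidin-2-one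
Product: 14 (2R,3S)-3-(hydroxymethyl)-7-methoxy-2-(3,4,5-trimethoxyphenyl)-2,3-dihydrobenzofuran-5-carbaldehyde, via acetal alcohol 13 (not isolated)
Conditions: LiBH4, H2O (1 equiv), Et2O–THF, 0 °C; then 1 M aq. HCl, THF, rt
Reagents that add atoms: water, O
Why: Hydride reduction of the exocyclic imide carbonyl (reductive removal of the oxazolidinone auxiliary) is followed in the same flask by acid hydrolysis of the dimethyl acetal; once C9 is a carbinol, C8 is no longer acidic and the configuration is secure. The change of the C8 descriptor from R to S reflects only the lower CIP rank of CH2OH.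

Step 9
Reactants: 14 (2R,3S)-3-(hydroxymethyl)-7-methoxy-2-(3,4,5-trimethoxyphenyl)-2,3-dihydrobenzofuran-5-carbaldehyde; 15 methyl (triphenylphosphoranylidene)acetate
Product: 16 methyl (2E)-3-[(2R,3S)-3-(hydroxymethyl)-7-methoxy-2-(3,4,5-trimethoxyphenyl)-2,3-dihydrobenzofuran-5-yl]prop-2-enoate
Conditions: toluene, 70 °C
Reagents that add atoms: none
Why: Wittig olefination with an ester-stabilised ylide forms C7'=C8', is E-selective with aromatic aldehydes as usual, and tolerates the free primary alcohol.

Step 10
Reactants: 16 methyl (2E)-3-[(2R,3S)-3-(hydroxymethyl)-7-methoxy-2-(3,4,5-trimethoxyphenyl)-2,3-dihydrobenzofuran-5-yl]prop-2-enoate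
Product: 17 (2E)-3-[(2R,3S)-3-(hydroxymethyl)-7-methoxy-2-(3,4,5-trimethoxyphenyl)-2,3-dihydrobenzofuran-5-yl]prop-2-en-1-ol, the (7R,8S,7'E) target
Conditions: iBu2AlH (4.5 equiv), CH2Cl2, −78 to −40 °C; aq. potassium sodium tartrate
Reagents that add atoms: none
Why: 1,2-Reduction of the enoate by iBu2AlH at low temperature gives the allylic alcohol without conjugate reduction; one equivalent is consumed by the C9 hydroxyl, and the neutral tartrate work-up protects the cinnamyl-type alcohol and the benzylic C7–O4' bond.

## Compound list

1 | 4-hydroxy-3-iodo-5-methoxybenzaldehyde | COc1cc(C=O)cc(I)c1O | starting material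
2 | 4-formyl-2-iodo-6-methoxyphenyl acetate | COc1cc(C=O)cc(I)c1OC(C)=O | intermediate
3 | 5-ethynyl-1,2,3-trimethoxybenzene | C#Cc1cc(OC)c(OC)c(OC)c1 | starting material
4 | 4-formyl-2-methoxy-6-[(3,4,5-trimethoxyphenyl)ethynyl]phenyl acetate | COc1cc(C=O)cc(C#Cc2cc(OC)c(OC)c(OC)c2)c1OC(C)=O | intermediate
5 | 4-hydroxy-3-methoxy-5-[(3,4,5-trimethoxyphenyl)ethynyl]benzaldehyde | COc1cc(C#Cc2cc(C=O)cc(OC)c2O)cc(OC)c1OC | intermediate
6 | methyl 5-formyl-7-methoxy-2-(3,4,5-trimethoxyphenyl)benzofuran-3-carboxylate | COC(=O)c1c(-c2cc(OC)c(OC)c(OC)c2)oc2c(OC)cc(C=O)cc12 | intermediate
7 | methyl 5-(dimethoxymethyl)-7-methoxy-2-(3,4,5-trimethoxyphenyl)benzofuran-3-carboxylate | COC(=O)c1c(-c2cc(OC)c(OC)c(OC)c2)oc2c(OC)cc(C(OC)OC)cc12 | intermediate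
8 | methyl (2RS,3RS)-5-(dimethoxymethyl)-7-methoxy-2-(3,4,5-trimethoxyphenyl)-2,3-dihydrobenzofuran-3-carboxylate (racemic trans; the (2R,3R) enantiomer is drawn) | COc1cc([C@@H]2Oc3c(OC)cc(C(OC)OC)cc3[C@H]2C(=O)OC)cc(OC)c1OC | intermediate
9 | (4S)-4-benzyl-1,3-oxazolidin-2-one | O=C1N[C@@H](Cc2ccccc2)CO1 | starting material
10 | potassium (2RS,3RS)-5-(dimethoxymethyl)-7-methoxy-2-(3,4,5-trimethoxyphenyl)-2,3-dihydrobenzofuran-3-carboxylate (racemic trans; the (2R,3R) enantiomer is drawn) | COc1cc([C@@H]2Oc3c(OC)cc(C(OC)OC)cc3[C@H]2C(=O)[O-])cc(OC)c1OC.[K+] | intermediate (not isolated)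
11 | (2RS,3RS)-5-(dimethoxymethyl)-7-methoxy-2-(3,4,5-trimethoxyphenyl)-2,3-dihydrobenzofuran-3-carboxylic 2,2-dimethylpropanoic anhydride (racemic trans; the (2R,3R) enantiomer is drawn) | COc1cc([C@@H]2Oc3c(OC)cc(C(OC)OC)cc3[C@H]2C(=O)OC(=O)C(C)(C)C)cc(OC)c1OC | intermediate (not isolated)
12 | (4S)-4-benzyl-3-{[(2R,3R)-5-(dimethoxymethyl)-7-methoxy-2-(3,4,5-trimethoxyphenyl)-2,3-dihydrobenzofuran-3-yl]carbonyl}-1,3-oxazolidin-2-one | COc1cc([C@@H]2Oc3c(OC)cc(C(OC)OC)cc3[C@H]2C(=O)N4C(=O)OC[C@@H]4Cc5ccccc5)cc(OC)c1OC | intermediate
13 | [(2R,3S)-5-(dimethoxymethyl)-7-methoxy-2-(3,4,5-trimethoxyphenyl)-2,3-dihydrobenzofuran-3-yl]methanol | COc1cc([C@@H]2Oc3c(OC)cc(C(OC)OC)cc3[C@H]2CO)cc(OC)c1OC | intermediate (not isolated)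
14 | (2R,3S)-3-(hydroxymethyl)-7-methoxy-2-(3,4,5-trimethoxyphenyl)-2,3-dihydrobenzofuran-5-carbaldehyde | COc1cc([C@@H]2Oc3c(OC)cc(C=O)cc3[C@H]2CO)cc(OC)c1OC | intermediate
15 | methyl (triphenylphosphoranylidene)acetate | COC(=O)C=P(c1ccccc1)(c1ccccc1)c1ccccc1 | starting material
16 | methyl (2E)-3-[(2R,3S)-3-(hydroxymethyl)-7-methoxy-2-(3,4,5-trimethoxyphenyl)-2,3-dihydrobenzofuran-5-yl]prop-2-enoate | COc1cc([C@@H]2Oc3c(OC)cc(/C=C/C(=O)OC)cc3[C@H]2CO)cc(OC)c1OC | intermediate
17 | (2E)-3-[(2R,3S)-3-(hydroxymethyl)-7-methoxy-2-(3,4,5-trimethoxyphenyl)-2,3-dihydrobenzofuran-5-yl]prop-2-en-1-ol | COc1cc([C@@H]2Oc3c(OC)cc(/C=C/CO)cc3[C@H]2CO)cc(OC)c1OC | target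

## Step count and least certain steps

Total number of steps: 10. Longest linear sequence: 10 steps (1 to 17); 3, 9 and 15 are purchased.

Step 4 (key step). The most likely failure is protonolysis of the C8–palladium bond before CO insertion, so that the ring closes without taking up C9; the vinylpalladium species is formed in a medium that contains HI. Autoxidation of the formyl group under pressurised air is a second concern. Fallback: from 5, iodocyclisation (I2, NaHCO3, MeCN, rt; the same 5-endo-dig closure with iodine in place of palladium) would give 3-iodo-7-methoxy-2-(3,4,5-trimethoxyphenyl)benzofuran-5-carbaldehyde F1. Methoxycarbonylation of its C8–I bond with zerovalent palladium generated from Pd(OAc)2 and 1,1'-bis(diphenylphosphino)ferrocene (CO 1 atm, MeOH, Et3N, DMF, 70 °C) would then give 6, where the route is rejoined. The two bonds of the key step are thus formed in two operations, without an oxidant and without an acidic medium.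

Step 6. Further electron transfer to the product can cleave the benzylic C7–O4' bond and open the ring, passivation of the metal can stall the reaction, and incomplete equilibration would leave some cis ester. Fallback: from 7, hydrogenation over Rh/Al2O3 (H2 50 atm, EtOAc) should add hydrogen cis across C7=C8 to give racemic methyl (2RS,3SR)-5-(dimethoxymethyl)-7-methoxy-2-(3,4,5-trimethoxyphenyl)-2,3-dihydrobenzofuran-3-carboxylate F2. NaOMe in MeOH would then epimerise C8 to the trans ester 8, where the route is rejoined.

Step 7. The two imides may separate poorly. The mixed anhydride may be attacked at the pivaloyl carbonyl because the other acyl group is itself hindered. Enolisation or ketene formation at C8 under Et3N could add cis isomers to the mixture. Half of the material is lost in any case. Fallback: from 8, LiAlH4 (THF, 0 °C) with a dilute acid work-up would give racemic (2RS,3SR)-3-(hydroxymethyl)-7-methoxy-2-(3,4,5-trimethoxyphenyl)-2,3-dihydrobenzofuran-5-carbaldehyde F3. Its enantiomers would be separated by preparative chromatography on a chiral stationary phase (cellulose tris(3,5-dimethylphenylcarbamate)); the (2R,3S) enantiomer is 14, where the route is rejoined. This replaces covalent diastereomers by a physical separation of enantiomers and makes step 8 unnecessary.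

Step 8. With a hindered acyl group, hydride can attack the ring carbonyl of the auxiliary and open the oxazolidinone instead of releasing it. Early loss of the acetal would expose the formyl group to reduction. Fallback: from 12, MeOMgBr in MeOH–CH2Cl2 (0 °C) would transfer the acyl group to methanol and give methyl (2R,3R)-5-(dimethoxymethyl)-7-methoxy-2-(3,4,5-trimethoxyphenyl)-2,3-dihydrobenzofuran-3-carboxylate F4. Aqueous acid would free the aldehyde, methyl (2R,3R)-5-formyl-7-methoxy-2-(3,4,5-trimethoxyphenyl)-2,3-dihydrobenzofuran-3-carboxylate F5. Wittig reaction with 15 would give the diester methyl (2R,3R)-7-methoxy-5-[(1E)-3-methoxy-3-oxoprop-1-en-1-yl]-2-(3,4,5-trimethoxyphenyl)-2,3-dihydrobenzofuran-3-carboxylate F6. iBu2AlH would then reduce both ester groups at once to give 17, where the route is rejoined.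

## Further compounds

F1 | step 4 | 3-iodo-7-methoxy-2-(3,4,5-trimethoxyphenyl)benzofuran-5-carbaldehyde | COc1cc(-c2oc3c(OC)cc(C=O)cc3c2I)cc(OC)c1OC
F2 | step 6 | methyl (2RS,3SR)-5-(dimethoxymethyl)-7-methoxy-2-(3,4,5-trimethoxyphenyl)-2,3-dihydrobenzofuran-3-carboxylate (racemic cis; the (2R,3S) enantiomer is drawn) | COc1cc([C@@H]2Oc3c(OC)cc(C(OC)OC)cc3[C@@H]2C(=O)OC)cc(OC)c1OC
F3 | step 7 | (2RS,3SR)-3-(hydroxymethyl)-7-methoxy-2-(3,4,5-trimethoxyphenyl)-2,3-dihydrobenzofuran-5-carbaldehyde (racemic trans; the (2R,3S) enantiomer is drawn) | COc1cc([C@@H]2Oc3c(OC)cc(C=O)cc3[C@H]2CO)cc(OC)c1OC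
F4 | step 8 | methyl (2R,3R)-5-(dimethoxymethyl)-7-methoxy-2-(3,4,5-trimethoxyphenyl)-2,3-dihydrobenzofuran-3-carboxylate | COc1cc([C@@H]2Oc3c(OC)cc(C(OC)OC)cc3[C@H]2C(=O)OC)cc(OC)c1OC
F5 | step 8 | methyl (2R,3R)-5-formyl-7-methoxy-2-(3,4,5-trimethoxyphenyl)-2,3-dihydrobenzofuran-3-carboxylate | COc1cc([C@@H]2Oc3c(OC)cc(C=O)cc3[C@H]2C(=O)OC)cc(OC)c1OC
F6 | step 8 | methyl (2R,3R)-7-methoxy-5-[(1E)-3-methoxy-3-oxoprop-1-en-1-yl]-2-(3,4,5-trimethoxyphenyl)-2,3-dihydrobenzofuran-3-carboxylate | COc1cc([C@@H]2Oc3c(OC)cc(/C=C/C(=O)OC)cc3[C@H]2C(=O)OC)cc(OC)c1OC
A1 | alternative 1 | tert-butyl{[(2R,3S)-5-bromo-7-methoxy-2-(3,4,5-trimethoxyphenyl)-2,3-dihydrobenzofuran-3-yl]methoxy}dimethylsilane | COc1cc([C@@H]2Oc3c(OC)cc(Br)cc3[C@H]2CO[Si](C)(C)C(C)(C)C)cc(OC)c1OC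
A2 | alternative 1 | 4-bromo-2-{2-[(tert-butyldimethylsilyl)oxy]-1-[(4-methylphenyl)sulfonyl]ethyl}-6-methoxyphenol (racemic) | COc1cc(Br)cc(C(CO[Si](C)(C)C(C)(C)C)S(=O)(=O)c2ccc(C)cc2)c1O
A3 | alternative 1 | (2R,5R)-2,5-dimethyl-1-(3,4,5-trimethoxybenzyl)thiolan-1-ium bromide (drawn without implying which sulfide enantiomer matches the target series) | C[C@@H]1CC[C@@H](C)[S+]1Cc1cc(OC)c(OC)c(OC)c1.[Br-]
A4 | alternative 2 | trans-3-[5-bromo-2-(tert-butyldimethylsilyloxy)-3-methoxyphenyl]-2-(3,4,5-trimethoxyphenyl)oxetane (racemic; the (2S,3S) enantiomer is drawn) | COc1cc([C@H]2OC[C@@H]2c2cc(Br)cc(OC)c2O[Si](C)(C)C(C)(C)C)cc(OC)c1OC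
A5 | alternative 2 | (4-bromo-2-ethenyl-6-methoxyphenoxy)(tert-butyl)dimethylsilane | C=Cc1cc(Br)cc(OC)c1O[Si](C)(C)C(C)(C)C
A6 | alternative 2 | 3,4,5-trimethoxybenzaldehyde | COc1cc(C=O)cc(OC)c1OC
A7 | alternative 2 | [(2RS,3SR)-5-bromo-7-methoxy-2-(3,4,5-trimethoxyphenyl)-2,3-dihydrobenzofuran-3-yl]methanol (racemic trans; the (2R,3S) enantiomer is drawn) | COc1cc([C@@H]2Oc3c(OC)cc(Br)cc3[C@H]2CO)cc(OC)c1OC
A8 | alternative 3 | 1-{[(2R,3S)-5-bromo-7-methoxy-2-(3,4,5-trimethoxyphenyl)-2,3-dihydrobenzofuran-3-yl]methoxy}-2,2,6,6-tetramethylpiperidine | COc1cc([C@@H]2Oc3c(OC)cc(Br)cc3[C@H]2CON4C(C)(C)CCCC4(C)C)cc(OC)c1OC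
A9 | alternative 3 | 5-bromo-1-iodo-3-methoxy-2-{[(1R)-1-(3,4,5-trimethoxyphenyl)prop-2-en-1-yl]oxy}benzene | COc1cc([C@@H](C=C)Oc2c(I)cc(Br)cc2OC)cc(OC)c1OC
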